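The target is a p-quinol methyl ether: C4 of the dienone ring is a quinone carbonyl carbon in disguise, flanked by the C5 enol ether. The bond from C4 to the side-chain methine C2′ is therefore made by 1,2-addition of a configurationally defined secondary alkylmagnesium (C2′, from (S)-propylene oxide) to that carbonyl. The precursor is not a dienone but a tricycle: the C2=C3 bond of 2-allyl-5-methoxybenzoquinone is masked as an enantioenriched endo cyclopentadiene adduct, whose cage leaves only the convex face of the C4 carbonyl open. One operation joins both halves and sets C4 and C2′; O-methylation and retro-Diels–Alder then unveil the dienone.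

Key step: step 7

Assumption: the (R)-oxazaborolidinium catalyst of step 4 is taken to give adduct 5 as drawn; if it gives the mirror image, the (S)-catalyst is used and nothing else changes.

Locants: the target is numbered C1 (C=O) to C6 with C2′ as the side-chain methine. The tricycles are numbered as tricyclo[6.2.1.0^2,7]undecanes, whose C6 becomes C4 of the target.

Step 1
Reactants: 1 3,4-dimethoxyphenol
Product: 2 1,2-dimethoxy-4-(prop-2-en-1-yloxy)benzene
Conditions: allyl bromide, K2CO3, acetone, reflux
Reagents that add atoms: allyl bromide, C=CCBr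
Why: Williamson ether synthesis, the phenoxide displacing bromide at the primary allylic carbon (SN2); no stereocentre is formed.

Step 2
Reactants: 2 1,2-dimethoxy-4-(prop-2-en-1-yloxy)benzene
Product: 3 4,5-dimethoxy-2-(prop-2-en-1-yl)phenol
Conditions: PhNEt2, 190 °C
Reagents that add atoms: none
Why: Aromatic Claisen rearrangement ([3,3]) to the ortho position that is not flanked by a methoxy group, followed by tautomerisation to the phenol; no stereocentre is formed.

Step 3
Reactants: 3 4,5-dimethoxy-2-(prop-2-en-1-yl)phenol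
Product: 4 2-methoxy-5-(prop-2-en-1-yl)cyclohexa-2,5-diene-1,4-dione
Conditions: PhI(OAc)2, MeCN/H2O, 0 °C
Reagents that add atoms: water, O
Why: Hypervalent-iodine oxidative dearomatisation of a p-methoxyphenol, in which water adds para to the phenol oxygen and the hemiketal loses methanol to give the p-quinone; no stereocentre is formed.

Step 4
Reactants: 4 2-methoxy-5-(prop-2-en-1-yl)cyclohexa-2,5-diene-1,4-dione
Product: 5 (1R,2S,7R,8S)-5-methoxy-2-(prop-2-en-1-yl)tricyclo[6.2.1.0^2,7]undeca-4,9-diene-3,6-dione (endo adduct, allyl and H7 exo)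
Conditions: cyclopentadiene, (R)-o-tolyl oxazaborolidinium triflimide (20 mol %), CH2Cl2, −78 °C
Reagents that add atoms: cyclopentadiene, C1C=CC=C1
Why: Catalytic enantioselective Diels–Alder reaction, in which the chiral Lewis acid activates the quinone and cyclopentadiene adds suprafacially and endo to the allyl-bearing C2=C3 bond (the methoxy-bearing C5=C6 bond is deactivated as a vinylogous ester), so the four new centres are set relative to one another by the endo transition state and in the absolute sense by the catalyst.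

Step 5
Reactants: 6 4-bromo-1,2-dimethoxybenzene; 7 (S)-2-methyloxirane
Product: 9 (2S)-1-(3,4-dimethoxyphenyl)propan-2-ol, via arylmagnesium bromide 8 (not isolated)
Conditions: Mg, THF; then CuI (10 mol %), 7, −30 → 0 °C; aq NH4Cl
Reagents that add atoms: none
Why: Copper-catalysed ring opening of the epoxide by the aryl Grignard reagent at the unsubstituted carbon (SN2), which leaves the stereocentre of 7 untouched.

Step 6
Reactants: 9 (2S)-1-(3,4-dimethoxyphenyl)propan-2-ol
Product: 10 4-[(2R)-2-iodopropyl]-1,2-dimethoxybenzene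
Conditions: PPh3, I2, N-methylimidazole, CH2Cl2, −10 °C
Reagents that add atoms: iodine, II
Why: Appel reaction, iodide displacing the alkoxyphosphonium group by SN2 with inversion (S alcohol to R iodide), the cold non-ionising medium limiting aryl participation and iodide exchange.

Step 7
Reactants: 10 4-[(2R)-2-iodopropyl]-1,2-dimethoxybenzene; 5 (1R,2S,7R,8S)-5-methoxy-2-(prop-2-en-1-yl)tricyclo[6.2.1.0^2,7]undeca-4,9-diene-3,6-dione
Product: 13 (1R,2S,6R,7R,8S)-6-[(2R)-1-(3,4-dimethoxyphenyl)propan-2-yl]-6-hydroxy-5-methoxy-2-(prop-2-en-1-yl)tricyclo[6.2.1.0^2,7]undeca-4,9-dien-3-one, via secondary alkyllithium 11 (not isolated), via mixed dialkylmagnesium 12 (not isolated)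
Conditions: t-BuLi (2.2 equiv), pentane/Et2O, −100 °C; Me3SiCH2MgCl, −100 → −50 °C; then 5, THF, −78 → −50 °C; aq NH4Cl
Reagents that add atoms: none
Why: Iodine–lithium exchange on 10 at −100 °C and immediate Li→Mg transmetalation proceed with retention and give a secondary alkylmagnesium that holds its configuration at −50 °C; its carbanion carbon then adds, again with retention, to the C6 carbonyl of 5 (the future C4) through a magnesium chelate with the neighbouring enol ether oxygen. The closest known reaction type is the stereoretentive addition of optically enriched secondary alkylmagnesium reagents to ketones, combined with convex-face 1,2-additions to endo cyclopentadiene–quinone adducts. No ring is closed. The new quaternary centre (future C4, R) is controlled by the tricycle, because the concave face of C6=O lies under the C9=C10 bridge and the nucleophile must enter from the exo face, syn to H7; the methine centre (future C2′, R) is controlled by the reagent, which carries the configuration of (S)-2-methyloxirane through one inversion and three retentive events. The step needs site selectivity between two carbonyls and 1,2- over conjugate addition: C3=O is a vinylogous ester next to the quaternary C2, whereas C6=O is an α-alkoxy enone carbonyl that chelates magnesium. Enolisation at H7 is the main competing path and is held back by the low temperature.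

Step 8
Reactants: 13 (1R,2S,6R,7R,8S)-6-[(2R)-1-(3,4-dimethoxyphenyl)propan-2-yl]-6-hydroxy-5-methoxy-2-(prop-2-en-1-yl)tricyclo[6.2.1.0^2,7]undeca-4,9-dien-3-one
Product: 14 (1R,2S,6R,7R,8S)-6-[(2R)-1-(3,4-dimethoxyphenyl)propan-2-yl]-5,6-dimethoxy-2-(prop-2-en-1-yl)tricyclo[6.2.1.0^2,7]undeca-4,9-dien-3-one
Conditions: KH, THF, 0 °C; MeI, 0 °C → rt
Reagents that add atoms: iodomethane, CI
Why: Williamson O-methylation of the potassium alkoxide, clean because 13 has no enolisable hydrogen (C2 is quaternary) and no stereocentre is touched.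

Step 9
Reactants: 14 (1R,2S,6R,7R,8S)-6-[(2R)-1-(3,4-dimethoxyphenyl)propan-2-yl]-5,6-dimethoxy-2-(prop-2-en-1-yl)tricyclo[6.2.1.0^2,7]undeca-4,9-dien-3-one
Product: 15 (4R)-4-[(2R)-1-(3,4-dimethoxyphenyl)propan-2-yl]-4,5-dimethoxy-2-(prop-2-en-1-yl)cyclohexa-2,5-dien-1-one
Conditions: Ph2O, 220 °C
Reagents that add atoms: none
Why: Retro-Diels–Alder reaction, a thermal cycloreversion that expels cyclopentadiene, is helped by the quaternary ring-fusion carbon and the cross-conjugated dienone it forms, and removes only the four temporary stereocentres while C4 and C2′ are not involved.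

Compound list
1 | 3,4-dimethoxyphenol | COc1ccc(O)cc1OC | starting material
2 | 1,2-dimethoxy-4-(prop-2-en-1-yloxy)benzene | C=CCOc1ccc(OC)c(OC)c1 | intermediate
3 | 4,5-dimethoxy-2-(prop-2-en-1-yl)phenol | C=CCc1cc(OC)c(OC)cc1O | intermediate
4 | 2-methoxy-5-(prop-2-en-1-yl)cyclohexa-2,5-diene-1,4-dione | C=CCC1=CC(=O)C(OC)=CC1=O | intermediate
5 | (1R,2S,7R,8S)-5-methoxy-2-(prop-2-en-1-yl)tricyclo[6.2.1.0^2,7]undeca-4,9-diene-3,6-dione | COC1=CC(=O)[C@@]2(CC=C)[C@H]3C=C[C@H](C3)[C@H]2C1=O | intermediate
6 | 4-bromo-1,2-dimethoxybenzene | COc1ccc(Br)cc1OC | starting material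
7 | (S)-2-methyloxirane | C[C@H]1CO1 | starting material
8 | (3,4-dimethoxyphenyl)magnesium bromide | COc1ccc([Mg]Br)cc1OC | intermediate (not isolated)
9 | (2S)-1-(3,4-dimethoxyphenyl)propan-2-ol | C[C@H](O)Cc1ccc(OC)c(OC)c1 | intermediate
10 | 4-[(2R)-2-iodopropyl]-1,2-dimethoxybenzene | C[C@@H](I)Cc1ccc(OC)c(OC)c1 | intermediate
11 | [(2R)-1-(3,4-dimethoxyphenyl)propan-2-yl]lithium | C[C@@H]([Li])Cc1ccc(OC)c(OC)c1 | intermediate (not isolated)
12 | [(2R)-1-(3,4-dimethoxyphenyl)propan-2-yl][(trimethylsilyl)methyl]magnesium | C[C@@H]([Mg]C[Si](C)(C)C)Cc1ccc(OC)c(OC)c1 | intermediate (not isolated)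
13 | (1R,2S,6R,7R,8S)-6-[(2R)-1-(3,4-dimethoxyphenyl)propan-2-yl]-6-hydroxy-5-methoxy-2-(prop-2-en-1-yl)tricyclo[6.2.1.0^2,7]undeca-4,9-dien-3-one | COC1=CC(=O)[C@@]2(CC=C)[C@H]3C=C[C@H](C3)[C@H]2[C@]1(O)[C@H](C)Cc1ccc(OC)c(OC)c1 | intermediate
14 | (1R,2S,6R,7R,8S)-6-[(2R)-1-(3,4-dimethoxyphenyl)propan-2-yl]-5,6-dimethoxy-2-(prop-2-en-1-yl)tricyclo[6.2.1.0^2,7]undeca-4,9-dien-3-one | COC1=CC(=O)[C@@]2(CC=C)[C@H]3C=C[C@H](C3)[C@H]2[C@]1(OC)[C@H](C)Cc1ccc(OC)c(OC)c1 | intermediate
15 | (4R)-4-[(2R)-1-(3,4-dimethoxyphenyl)propan-2-yl]-4,5-dimethoxy-2-(prop-2-en-1-yl)cyclohexa-2,5-dien-1-one | C=CCC1=C[C@](OC)([C@H](C)Cc2ccc(OC)c(OC)c2)C(OC)=CC1=O | target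

Total step count: 9. Longest linear sequence: 7 steps (1, 2, 3, 4, 7, 8, 9); the side-chain branch (5, 6) joins at step 7.

Steps most likely to fail

Step 7. The branched secondary alkyl group may not transfer to the hindered C6 ketone of 5 because deprotonation at H7 or β-hydride reduction is faster, and a slow transmetalation would let the alkyllithium epimerise. The fallback sets out from quinone 4 and returns at 15; it makes the bond on the flat, non-enolisable quinone instead of the tricycle. Dialkylmagnesium 12 would be added to 4 in THF at −78 °C. 1,2-Addition at the carbonyl next to the methoxy-bearing carbon (the other carbonyl is a vinylogous ester beside the allyl group) should give (4R)-4-[(2R)-1-(3,4-dimethoxyphenyl)propan-2-yl]-4-hydroxy-5-methoxy-2-(prop-2-en-1-yl)cyclohexa-2,5-dien-1-one F1 together with its C4 epimer. Facial bias would then rest only on the magnesium chelate and on stacking of the dimethoxyphenyl ring over the quinone, so the epimers would be separated by chromatography. O-Methylation of F1 (KH, MeI, THF) would give 15.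

Step 6. Participation of the electron-rich aryl ring (phenonium ion) or iodide–iodide exchange may erode the configuration during the OH to I exchange. The fallback sets out from bromide 6 and returns at 10; it builds the stereocentre by reagent-controlled lithiation–borylation and installs iodine by an invertive iododeboronation. Grignard reagent 8, made from 6, would react with 2-(iodomethyl)-4,4,5,5-tetramethyl-1,3,2-dioxaborolane in a Matteson-type homologation to give 2-(3,4-dimethoxybenzyl)-4,4,5,5-tetramethyl-1,3,2-dioxaborolane F2. Ethyl N,N-diisopropylcarbamate would be lithiated with s-BuLi/(+)-sparteine (Et2O, −78 °C) and treated with F2, then MgBr2·OEt2 at reflux. Borylation with retention and 1,2-migration with inversion should give (S)-2-[1-(3,4-dimethoxyphenyl)propan-2-yl]-4,4,5,5-tetramethyl-1,3,2-dioxaborolane F3. Addition of 3,5-bis(trifluoromethyl)phenyllithium would give lithium [3,5-bis(trifluoromethyl)phenyl][(2S)-1-(3,4-dimethoxyphenyl)propan-2-yl](pinacolato)borate F4, and iodine should convert it into 10 with inversion.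

Step 4. The catalysed cycloaddition may show insufficient enantioselectivity or site selectivity on this untested quinone. The fallback sets out from 4 and returns at 13; it replaces catalyst control by a resolution through the key step. Uncatalysed cycloaddition of 4 with cyclopentadiene (CH2Cl2, 0 °C) would give 5 as a racemate with (1S,2R,7S,8R)-5-methoxy-2-(prop-2-en-1-yl)tricyclo[6.2.1.0^2,7]undeca-4,9-diene-3,6-dione F5. Step 7 run on the racemate would convert F5 into (1S,2R,6S,7S,8R)-6-[(2R)-1-(3,4-dimethoxyphenyl)propan-2-yl]-6-hydroxy-5-methoxy-2-(prop-2-en-1-yl)tricyclo[6.2.1.0^2,7]undeca-4,9-dien-3-one F6. F6 differs from 13 at five centres and should be removed by chromatography, after which 13 continues as in the route.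

Further compounds
F1 | step 7 | (4R)-4-[(2R)-1-(3,4-dimethoxyphenyl)propan-2-yl]-4-hydroxy-5-methoxy-2-(prop-2-en-1-yl)cyclohexa-2,5-dien-1-one | C=CCC1=C[C@](O)([C@H](C)Cc2ccc(OC)c(OC)c2)C(OC)=CC1=O
F2 | step 6 | 2-(3,4-dimethoxybenzyl)-4,4,5,5-tetramethyl-1,3,2-dioxaborolane | COc1ccc(CB2OC(C)(C)C(C)(C)O2)cc1OC
F3 | step 6 | (S)-2-[1-(3,4-dimethoxyphenyl)propan-2-yl]-4,4,5,5-tetramethyl-1,3,2-dioxaborolane | C[C@H](B1OC(C)(C)C(C)(C)O1)Cc1ccc(OC)c(OC)c1
F4 | step 6 | lithium [3,5-bis(trifluoromethyl)phenyl][(2S)-1-(3,4-dimethoxyphenyl)propan-2-yl](pinacolato)borate | C[C@H]([B-]1(OC(C)(C)C(C)(C)O1)c1cc(C(F)(F)F)cc(C(F)(F)F)c1)Cc1ccc(OC)c(OC)c1.[Li+]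
F5 | step 4 | (1S,2R,7S,8R)-5-methoxy-2-(prop-2-en-1-yl)tricyclo[6.2.1.0^2,7]undeca-4,9-diene-3,6-dione | COC1=CC(=O)[C@]2(CC=C)[C@@H]3C=C[C@@H](C3)[C@@H]2C1=O
F6 | step 4 | (1S,2R,6S,7S,8R)-6-[(2R)-1-(3,4-dimethoxyphenyl)propan-2-yl]-6-hydroxy-5-methoxy-2-(prop-2-en-1-yl)tricyclo[6.2.1.0^2,7]undeca-4,9-dien-3-one | COC1=CC(=O)[C@]2(CC=C)[C@@H]3C=C[C@@H](C3)[C@@H]2[C@@]1(O)[C@H](C)Cc1ccc(OC)c(OC)c1
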